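**Retrosynthetic overview**

1. The lactone C6–O bond and the C15–OAc bond are disconnected together: a palladium-catalysed oxidative 1,4-acetoxy-lactonisation of a ring A diene acid (C15=C4–C5=C6, acrylic acid on C7) closes ring B, sets C6 and the C4=C5 geometry; only desilylation and C14 oxidation follow.
2. Ring A (ten-membered carbocycle) is opened at C2–C3: intramolecular chromium-catalysed Nozaki–Hiyama–Kishi allylation of a 2-(bromomethyl)diene onto the C2 enal (sets C2).
3. The open chain is cut at C4–C5: Sonogashira coupling with 2-bromoallyl alcohol, then cis-semi-reduction to the 5Z diene.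
4. C7–C8 comes from an asymmetric, syn-selective 2-(tert-butoxycarbonyl)allylation of a C8 aldehyde with an enynyl Baylis–Hillman bromide (sets C7 and C8).
5. The bromide comes from 3-(trimethylsilyl)propynal and tert-butyl acrylate; the aldehyde from pent-4-enal and glyoxal dimethyl acetal (fixes C1=C10). Ring A is formed first, ring B (lactone) last.

Assumption: L* is the antipode of 1,8-bis(4-isopropyl-4,5-dihydrooxazol-2-yl)-3,6-diphenyl-9H-carbazole that directs allylchromium reagents to the Si face of aldehydes (the sense is not established for these substrates and must be confirmed by a trial allylation); locants C1–C15 in the explanations are germacrane numbering.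

**Step 1**
Reactants: 1 3-(trimethylsilyl)prop-2-ynal; 2 tert-butyl prop-2-enoate
Product: 3 tert-butyl 3-hydroxy-2-methylidene-5-(trimethylsilyl)pent-4-ynoate (racemic)
Conditions: DABCO (20 mol%), neat, rt
Reagents that add atoms: none
Why: Morita–Baylis–Hillman reaction in which the electrophilic ynal traps the DABCO–acrylate zwitterion; the carbinol centre needs no control because it becomes sp2 in step 2.

**Step 2**
Reactants: 3 tert-butyl 3-hydroxy-2-methylidene-5-(trimethylsilyl)pent-4-ynoate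
Product: 4 tert-butyl (2Z)-2-(bromomethyl)-5-(trimethylsilyl)pent-2-en-4-ynoate
Conditions: PBr3 (0.4 equiv), Et2O, −10 to 0 °C
Reagents that add atoms: phosphorus tribromide, BrP(Br)Br
Why: SN2' bromination of a Baylis–Hillman alcohol with allylic transposition gives the conjugated primary bromide with the alkynyl group trans to the ester; either alkene isomer converges at the allylchromium stage of step 7.

**Step 3**
Reactants: 5 pent-4-enal; 6 2,2-dimethoxyacetaldehyde
Product: 7 (2E)-4,4-dimethoxy-2-(prop-2-en-1-yl)but-2-enal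
Conditions: pyrrolidine (10 mol%), PhCO2H (10 mol%), toluene, 40 °C, slow addition of 5
Reagents that add atoms: none
Why: amine/acid-catalysed crossed aldol condensation (enamine of 5 adds to the non-enolisable glyoxal monoacetal, then dehydration) gives the thermodynamic E-enal with CHO trans to the acetal carbon, which fixes the later C1=C10 geometry (C14 trans to C2).

**Step 4**
Reactants: 7 (2E)-4,4-dimethoxy-2-(prop-2-en-1-yl)but-2-enal
Product: 8 (2E)-4,4-dimethoxy-2-(prop-2-en-1-yl)but-2-en-1-ol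
Conditions: NaBH4, CeCl3·7H2O, MeOH, −20 °C
Reagents that add atoms: none
Why: Luche reduction is 1,2-selective for the enal and leaves the alkenes and the acetal untouched.

**Step 5**
Reactants: 8 (2E)-4,4-dimethoxy-2-(prop-2-en-1-yl)but-2-en-1-ol
Product: 9 tert-butyl{[(2E)-4,4-dimethoxy-2-(prop-2-en-1-yl)but-2-en-1-yl]oxy}dimethylsilane
Conditions: TBSCl, imidazole, DMF, rt
Reagents that add atoms: tert-butyldimethylsilyl chloride, CC(C)(C)[Si](C)(C)Cl
Why: standard silylation of a primary allylic alcohol (this oxygen becomes the C14 aldehyde at the end).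

**Step 6**
Reactants: 9 tert-butyl{[(2E)-4,4-dimethoxy-2-(prop-2-en-1-yl)but-2-en-1-yl]oxy}dimethylsilane
Product: 10 (3E)-3-{[tert-butyl(dimethyl)silyloxy]methyl}-5,5-dimethoxypent-3-enal
Conditions: OsO4 (2 mol%), NaIO4, 2,6-lutidine, 1,4-dioxane/H2O (3:1), rt
Reagents that add atoms: osmium tetroxide, O=[Os](=O)(=O)=O; sodium periodate, [Na+].[O-]I(=O)(=O)=O (re-oxidant that supplies the oxygen)
Why: Lemieux–Johnson cleavage takes the unhindered monosubstituted alkene in preference to the trisubstituted alkene, which is hindered and deactivated by its two allylic C–O carbons; lutidine buffering keeps the acetal and the β,γ-unsaturated aldehyde intact.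

**Step 7**
Reactants: 10 (3E)-3-{[tert-butyl(dimethyl)silyloxy]methyl}-5,5-dimethoxypent-3-enal; 4 tert-butyl (2Z)-2-(bromomethyl)-5-(trimethylsilyl)pent-2-en-4-ynoate
Product: 12 tert-butyl (3R,4R,6E)-6-{[tert-butyl(dimethyl)silyloxy]methyl}-3-ethynyl-4-hydroxy-8,8-dimethoxy-2-methylideneoct-6-enoate, via bis-silyl adduct 11 (not isolated)
Conditions: CrCl2 (10 mol%), L* (12 mol%), Mn, Me3SiCl, i-Pr2NEt (30 mol%), THF, 0 °C to rt; then K2CO3, MeOH, 0 °C
Reagents that add atoms: none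
Why: catalytic asymmetric Nozaki–Hiyama–Kishi 2-(alkoxycarbonyl)allylation in which the allylchromium from 4 (alkynyl cis to CH2Cr, silyl group blocking attack through the alkyne terminus) adds through its γ-carbon in a chair transition state to the Si face of 10 selected by L*, setting C8 (4R) and, through the syn preference of this Z-type reagent, C7 (3R); methanolysis then removes both trimethylsilyl groups.

**Step 8**
Reactants: 12 tert-butyl (3R,4R,6E)-6-{[tert-butyl(dimethyl)silyloxy]methyl}-3-ethynyl-4-hydroxy-8,8-dimethoxy-2-methylideneoct-6-enoate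
Product: 13 tert-butyl (3R,4R,6E)-6-{[tert-butyl(dimethyl)silyloxy]methyl}-3-ethynyl-8,8-dimethoxy-2-methylidene-4-(3-methylbutanoyloxy)oct-6-enoate
Conditions: 3-methylbutanoyl chloride, pyridine, DMAP (cat.), CH2Cl2, 0 °C to rt
Reagents that add atoms: 3-methylbutanoyl chloride, CC(C)CC(=O)Cl
Why: DMAP-catalysed acylation installs the isovalerate on O8 and prevents later lactol or lactone formation from this oxygen.

**Step 9**
Reactants: 13 tert-butyl (3R,4R,6E)-6-{[tert-butyl(dimethyl)silyloxy]methyl}-3-ethynyl-8,8-dimethoxy-2-methylidene-4-(3-methylbutanoyloxy)oct-6-enoate; 14 2-bromoprop-2-en-1-ol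
Product: 15 tert-butyl (3R,4R,6E)-6-{[tert-butyl(dimethyl)silyloxy]methyl}-3-[3-(hydroxymethyl)but-3-en-1-yn-1-yl]-8,8-dimethoxy-2-methylidene-4-(3-methylbutanoyloxy)oct-6-enoate
Conditions: Pd(PPh3)2Cl2 (5 mol%), CuI (10 mol%), i-Pr2NH, THF, rt
Reagents that add atoms: none
Why: Sonogashira coupling of the terminal alkyne with the vinyl bromide forms C4–C5 under mild amine conditions that tolerate the free allylic alcohol and do not isomerise the skipped enyne at C7.

**Step 10**
Reactants: 15 tert-butyl (3R,4R,6E)-6-{[tert-butyl(dimethyl)silyloxy]methyl}-3-[3-(hydroxymethyl)but-3-en-1-yn-1-yl]-8,8-dimethoxy-2-methylidene-4-(3-methylbutanoyloxy)oct-6-enoate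
Product: 17 tert-butyl (3R,4R,6E)-6-{[tert-butyl(dimethyl)silyloxy]methyl}-3-[(1Z)-3-(hydroxymethyl)buta-1,3-dien-1-yl]-2-methylidene-4-(3-methylbutanoyloxy)-8-oxooct-6-enoate, via dienyl acetal 16 (not isolated)
Conditions: Zn (activated with Cu(OAc)2 and AgNO3), MeOH/H2O (1:1), rt; filter; then PPTS (20 mol%), acetone/H2O (10:1), rt (keep below 30 °C)
Reagents that add atoms: water, O
Why: activated zinc reduces only the conjugated enyne triple bond with cis delivery of hydrogen (5Z diene), and the allylic dimethyl acetal is then hydrolysed by PPTS under conditions that spare the silyl ether and the tert-butyl ester.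

**Step 11**
Reactants: 17 tert-butyl (3R,4R,6E)-6-{[tert-butyl(dimethyl)silyloxy]methyl}-3-[(1Z)-3-(hydroxymethyl)buta-1,3-dien-1-yl]-2-methylidene-4-(3-methylbutanoyloxy)-8-oxooct-6-enoate
Product: 18 tert-butyl (3R,4R,6E)-3-[(1Z)-3-(bromomethyl)buta-1,3-dien-1-yl]-6-{[tert-butyl(dimethyl)silyloxy]methyl}-2-methylidene-4-(3-methylbutanoyloxy)-8-oxooct-6-enoate
Conditions: CBr4, PPh3, CH2Cl2, −20 to 0 °C
Reagents that add atoms: carbon tetrabromide, BrC(Br)(Br)Br
Why: Appel bromination converts the primary allylic alcohol to the bromide under neutral conditions (SN2 and SN2' give the same product because both allyl termini are CH2).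

**Step 12**
Reactants: 18 tert-butyl (3R,4R,6E)-3-[(1Z)-3-(bromomethyl)buta-1,3-dien-1-yl]-6-{[tert-butyl(dimethyl)silyloxy]methyl}-2-methylidene-4-(3-methylbutanoyloxy)-8-oxooct-6-enoate
Product: 20 tert-butyl 2-[(1R,2Z,6S,7E,10R)-8-{[tert-butyl(dimethyl)silyloxy]methyl}-6-hydroxy-4-methylidene-10-(3-methylbutanoyloxy)cyclodeca-2,7-dien-1-yl]prop-2-enoate, via trimethylsilyl ether 19 (not isolated)
Conditions: CrCl2 (20 mol%), L* (24 mol%), Mn, Me3SiCl, i-Pr2NEt, THF, rt, 18 added over 12 h (final 5 mM); then aq. citric acid, THF, 0 °C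
Reagents that add atoms: none
Why: intramolecular catalytic asymmetric Nozaki–Hiyama–Kishi allylation closes ring A, the 2-substituted allylchromium (both termini CH2) adding 1,2 to the enal on the Si face directed by L* to set C2 as S; the macrocyclic bias may reinforce or oppose the ligand, and slow addition keeps the substrate dilute.

**Step 13**
Reactants: 20 tert-butyl 2-[(1R,2Z,6S,7E,10R)-8-{[tert-butyl(dimethyl)silyloxy]methyl}-6-hydroxy-4-methylidene-10-(3-methylbutanoyloxy)cyclodeca-2,7-dien-1-yl]prop-2-enoate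
Product: 22 2-[(1R,2Z,6S,7E,10R)-6-[tert-butyl(dimethyl)silyloxy]-8-{[tert-butyl(dimethyl)silyloxy]methyl}-4-methylidene-10-(3-methylbutanoyloxy)cyclodeca-2,7-dien-1-yl]prop-2-enoic acid, via silyl ester 21 (not isolated)
Conditions: TBSOTf (3.5 equiv), 2,6-lutidine, CH2Cl2, 0 °C to rt; then K2CO3, THF/H2O, 0 °C
Reagents that add atoms: tert-butyldimethylsilyl trifluoromethanesulfonate, CC(C)(C)[Si](C)(C)OS(=O)(=O)C(F)(F)F
Why: TBSOTf/2,6-lutidine silylates the C2 alcohol and converts the tert-butyl ester into the silyl ester with loss of isobutene, which hydrolyses to the free acid on mild aqueous work-up without touching the isovalerate.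

**Step 14**
Reactants: 22 2-[(1R,2Z,6S,7E,10R)-6-[tert-butyl(dimethyl)silyloxy]-8-{[tert-butyl(dimethyl)silyloxy]methyl}-4-methylidene-10-(3-methylbutanoyloxy)cyclodeca-2,7-dien-1-yl]prop-2-enoic acid
Product: 23 (3aR,4R,6E,8S,10E,11aR)-10-(acetyloxymethyl)-8-[tert-butyl(dimethyl)silyloxy]-6-{[tert-butyl(dimethyl)silyloxy]methyl}-3-methylidene-2-oxo-2,3,3a,4,5,8,9,11a-octahydrocyclodeca[b]furan-4-yl 3-methylbutanoate
Conditions: Pd(OAc)2 (10 mol%), 1,4-benzoquinone (2 equiv), LiOAc (2 equiv), AcOH/acetone (1:4), 25 °C, dark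
Reagents that add atoms: acetic acid, CC(=O)O
Why: Proposed new method: divalent palladium binds the semicyclic diene (C5=C6, C4=C15) and the acrylic carboxylate adds 5-exo to C6 from the face it occupies when H7 eclipses the Z-alkene (A(1,3) minimum), which closes ring B trans-fused (6R); the resulting η3-allylpalladium (C5–C4–C15) equilibrates by η3–η1–η3 slippage to the less strained isomer with C3 and C6 cis and is captured by acetate at the primary terminus C15, remote from the C6–O bond, giving the 4E allylic acetate while benzoquinone returns zerovalent palladium to the divalent state; the closest known reaction type is the palladium/benzoquinone 1,4-acetoxy-lactonisation of cyclic 1,3-dienes carrying a CH2CO2H arm, not yet shown for exocyclic dienes in medium rings, for acrylic acids as internal nucleophile or for trans-fused lactones.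

**Step 15**
Reactants: 23 (3aR,4R,6E,8S,10E,11aR)-10-(acetyloxymethyl)-8-[tert-butyl(dimethyl)silyloxy]-6-{[tert-butyl(dimethyl)silyloxy]methyl}-3-methylidene-2-oxo-2,3,3a,4,5,8,9,11a-octahydrocyclodeca[b]furan-4-yl 3-methylbutanoate
Product: 24 (3aR,4R,6E,8S,10E,11aR)-10-(acetyloxymethyl)-8-hydroxy-6-(hydroxymethyl)-3-methylidene-2-oxo-2,3,3a,4,5,8,9,11a-octahydrocyclodeca[b]furan-4-yl 3-methylbutanoate
Conditions: HF·pyridine, pyridine/THF, 0 °C to rt
Reagents that add atoms: none
Why: buffered HF·pyridine cleaves both silyl ethers without acyl migration or addition to the α-methylene lactone.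

**Step 16**
Reactants: 24 (3aR,4R,6E,8S,10E,11aR)-10-(acetyloxymethyl)-8-hydroxy-6-(hydroxymethyl)-3-methylidene-2-oxo-2,3,3a,4,5,8,9,11a-octahydrocyclodeca[b]furan-4-yl 3-methylbutanoate
Product: 25 (3aR,4R,6E,8S,10E,11aR)-10-(acetyloxymethyl)-6-formyl-8-hydroxy-3-methylidene-2-oxo-2,3,3a,4,5,8,9,11a-octahydrocyclodeca[b]furan-4-yl 3-methylbutanoate (CNP0524123.1)
Conditions: TEMPO (20 mol%), PhI(OAc)2 (1.1 equiv), CH2Cl2, rt
Reagents that add atoms: none
Why: TEMPO/PhI(OAc)2 oxidation is selective for the primary allylic alcohol over the secondary one, giving the C14 enal whose E geometry (CHO trans to C2) prevents lactol formation with the C2 hydroxyl.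

**Compound list**

1 | 3-(trimethylsilyl)prop-2-ynal | C[Si](C)(C)C#CC=O | starting material
2 | tert-butyl prop-2-enoate | C=CC(=O)OC(C)(C)C | starting material
3 | tert-butyl 3-hydroxy-2-methylidene-5-(trimethylsilyl)pent-4-ynoate (racemic) | C=C(C(=O)OC(C)(C)C)C(O)C#C[Si](C)(C)C | intermediate
4 | tert-butyl (2Z)-2-(bromomethyl)-5-(trimethylsilyl)pent-2-en-4-ynoate | BrC/C(C(=O)OC(C)(C)C)=C\C#C[Si](C)(C)C | intermediate
5 | pent-4-enal | C=CCCC=O | starting material
6 | 2,2-dimethoxyacetaldehyde | COC(OC)C=O | starting material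
7 | (2E)-4,4-dimethoxy-2-(prop-2-en-1-yl)but-2-enal | O=C/C(CC=C)=C/C(OC)OC | intermediate
8 | (2E)-4,4-dimethoxy-2-(prop-2-en-1-yl)but-2-en-1-ol | OC/C(CC=C)=C/C(OC)OC | intermediate
9 | tert-butyl{[(2E)-4,4-dimethoxy-2-(prop-2-en-1-yl)but-2-en-1-yl]oxy}dimethylsilane | CC(C)(C)[Si](C)(C)OC/C(CC=C)=C/C(OC)OC | intermediate
10 | (3E)-3-{[tert-butyl(dimethyl)silyloxy]methyl}-5,5-dimethoxypent-3-enal | O=CC/C(CO[Si](C)(C)C(C)(C)C)=C\C(OC)OC | intermediate
11 | tert-butyl (3S,4R,6E)-6-{[tert-butyl(dimethyl)silyloxy]methyl}-8,8-dimethoxy-2-methylidene-4-(trimethylsilyloxy)-3-[(trimethylsilyl)ethynyl]oct-6-enoate | C=C(C(=O)OC(C)(C)C)[C@@H](C#C[Si](C)(C)C)[C@H](O[Si](C)(C)C)C/C(CO[Si](C)(C)C(C)(C)C)=C\C(OC)OC | intermediate (not isolated)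
12 | tert-butyl (3R,4R,6E)-6-{[tert-butyl(dimethyl)silyloxy]methyl}-3-ethynyl-4-hydroxy-8,8-dimethoxy-2-methylideneoct-6-enoate | C=C(C(=O)OC(C)(C)C)[C@@H](C#C)[C@H](O)C/C(CO[Si](C)(C)C(C)(C)C)=C\C(OC)OC | intermediate
13 | tert-butyl (3R,4R,6E)-6-{[tert-butyl(dimethyl)silyloxy]methyl}-3-ethynyl-8,8-dimethoxy-2-methylidene-4-(3-methylbutanoyloxy)oct-6-enoate | C=C(C(=O)OC(C)(C)C)[C@@H](C#C)[C@H](OC(=O)CC(C)C)C/C(CO[Si](C)(C)C(C)(C)C)=C\C(OC)OC | intermediate
14 | 2-bromoprop-2-en-1-ol | OCC(Br)=C | starting material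
15 | tert-butyl (3R,4R,6E)-6-{[tert-butyl(dimethyl)silyloxy]methyl}-3-[3-(hydroxymethyl)but-3-en-1-yn-1-yl]-8,8-dimethoxy-2-methylidene-4-(3-methylbutanoyloxy)oct-6-enoate | C=C(C(=O)OC(C)(C)C)[C@@H](C#CC(=C)CO)[C@H](OC(=O)CC(C)C)C/C(CO[Si](C)(C)C(C)(C)C)=C\C(OC)OC | intermediate
16 | tert-butyl (3R,4R,6E)-6-{[tert-butyl(dimethyl)silyloxy]methyl}-3-[(1Z)-3-(hydroxymethyl)buta-1,3-dien-1-yl]-8,8-dimethoxy-2-methylidene-4-(3-methylbutanoyloxy)oct-6-enoate | C=C(C(=O)OC(C)(C)C)[C@@H](/C=C\C(=C)CO)[C@H](OC(=O)CC(C)C)C/C(CO[Si](C)(C)C(C)(C)C)=C\C(OC)OC | intermediate (not isolated)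
17 | tert-butyl (3R,4R,6E)-6-{[tert-butyl(dimethyl)silyloxy]methyl}-3-[(1Z)-3-(hydroxymethyl)buta-1,3-dien-1-yl]-2-methylidene-4-(3-methylbutanoyloxy)-8-oxooct-6-enoate | C=C(C(=O)OC(C)(C)C)[C@@H](/C=C\C(=C)CO)[C@H](OC(=O)CC(C)C)C/C(CO[Si](C)(C)C(C)(C)C)=C\C=O | intermediate
18 | tert-butyl (3R,4R,6E)-3-[(1Z)-3-(bromomethyl)buta-1,3-dien-1-yl]-6-{[tert-butyl(dimethyl)silyloxy]methyl}-2-methylidene-4-(3-methylbutanoyloxy)-8-oxooct-6-enoate | C=C(C(=O)OC(C)(C)C)[C@@H](/C=C\C(=C)CBr)[C@H](OC(=O)CC(C)C)C/C(CO[Si](C)(C)C(C)(C)C)=C\C=O | intermediate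
19 | tert-butyl 2-[(1R,2Z,6S,7E,10R)-8-{[tert-butyl(dimethyl)silyloxy]methyl}-4-methylidene-10-(3-methylbutanoyloxy)-6-(trimethylsilyloxy)cyclodeca-2,7-dien-1-yl]prop-2-enoate | C=C(C(=O)OC(C)(C)C)[C@H]1/C=C\C(=C)C[C@H](O[Si](C)(C)C)/C=C(/CO[Si](C)(C)C(C)(C)C)C[C@H]1OC(=O)CC(C)C | intermediate (not isolated)
20 | tert-butyl 2-[(1R,2Z,6S,7E,10R)-8-{[tert-butyl(dimethyl)silyloxy]methyl}-6-hydroxy-4-methylidene-10-(3-methylbutanoyloxy)cyclodeca-2,7-dien-1-yl]prop-2-enoate | C=C(C(=O)OC(C)(C)C)[C@H]1/C=C\C(=C)C[C@H](O)/C=C(/CO[Si](C)(C)C(C)(C)C)C[C@H]1OC(=O)CC(C)C | intermediate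
21 | tert-butyl(dimethyl)silyl 2-[(1R,2Z,6S,7E,10R)-6-[tert-butyl(dimethyl)silyloxy]-8-{[tert-butyl(dimethyl)silyloxy]methyl}-4-methylidene-10-(3-methylbutanoyloxy)cyclodeca-2,7-dien-1-yl]prop-2-enoate | C=C(C(=O)O[Si](C)(C)C(C)(C)C)[C@H]1/C=C\C(=C)C[C@H](O[Si](C)(C)C(C)(C)C)/C=C(/CO[Si](C)(C)C(C)(C)C)C[C@H]1OC(=O)CC(C)C | intermediate (not isolated)
22 | 2-[(1R,2Z,6S,7E,10R)-6-[tert-butyl(dimethyl)silyloxy]-8-{[tert-butyl(dimethyl)silyloxy]methyl}-4-methylidene-10-(3-methylbutanoyloxy)cyclodeca-2,7-dien-1-yl]prop-2-enoic acid | C=C(C(=O)O)[C@H]1/C=C\C(=C)C[C@H](O[Si](C)(C)C(C)(C)C)/C=C(/CO[Si](C)(C)C(C)(C)C)C[C@H]1OC(=O)CC(C)C | intermediate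
23 | (3aR,4R,6E,8S,10E,11aR)-10-(acetyloxymethyl)-8-[tert-butyl(dimethyl)silyloxy]-6-{[tert-butyl(dimethyl)silyloxy]methyl}-3-methylidene-2-oxo-2,3,3a,4,5,8,9,11a-octahydrocyclodeca[b]furan-4-yl 3-methylbutanoate | C=C1C(=O)O[C@@H]2/C=C(/COC(C)=O)C[C@H](O[Si](C)(C)C(C)(C)C)/C=C(/CO[Si](C)(C)C(C)(C)C)C[C@@H](OC(=O)CC(C)C)[C@@H]12 | intermediate
24 | (3aR,4R,6E,8S,10E,11aR)-10-(acetyloxymethyl)-8-hydroxy-6-(hydroxymethyl)-3-methylidene-2-oxo-2,3,3a,4,5,8,9,11a-octahydrocyclodeca[b]furan-4-yl 3-methylbutanoate | C=C1C(=O)O[C@@H]2/C=C(/COC(C)=O)C[C@H](O)/C=C(/CO)C[C@@H](OC(=O)CC(C)C)[C@@H]12 | intermediate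
25 | (3aR,4R,6E,8S,10E,11aR)-10-(acetyloxymethyl)-6-formyl-8-hydroxy-3-methylidene-2-oxo-2,3,3a,4,5,8,9,11a-octahydrocyclodeca[b]furan-4-yl 3-methylbutanoate | C=C1C(=O)O[C@@H]2/C=C(/COC(C)=O)C[C@H](O)/C=C(/C=O)C[C@@H](OC(=O)CC(C)C)[C@@H]12 | target

**Totals and risks**

Total step count: 16. Longest linear sequence: 14 steps (steps 3 to 16, from pent-4-enal and 2,2-dimethoxyacetaldehyde).

The three steps most likely to fail:

Step 14 (the proposed new step). Acetate may be captured at C5 instead of C15, the allyl intermediate may give the ring-trans C4=C5 isomer, or the diene may react with benzoquinone in a Diels–Alder reaction. The fallback uses known chemistry and sets out from 22. Iodolactonisation (I2, NaHCO3, MeCN, 0 °C) adds the carboxylate to C6 and iodine to C5 anti across the Z-alkene, under the same A(1,3) control, to give the allylic iodolactone (3aR,4R,6E,8S,11S,11aS)-8-[tert-butyl(dimethyl)silyloxy]-6-{[tert-butyl(dimethyl)silyloxy]methyl}-11-iodo-3,10-dimethylidene-2-oxo-2,3,3a,4,5,8,9,10,11,11a-decahydrocyclodeca[b]furan-4-yl 3-methylbutanoate F1. Treatment of this with AgOAc in AcOH replaces iodide by acetate with allylic transposition to the primary, trisubstituted allylic acetate, and the route is rejoined at 23.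

Step 12. Ring closure under catalytic, slow-addition conditions may be inefficient, and the ligand may be mismatched with the macrocyclic bias at C2. The fallback sets out from 18. Stoichiometric CrCl2 in THF/DMF at high dilution, without ligand, closes ring A and gives 20 mixed with its C2 epimer tert-butyl 2-[(1R,2Z,6R,7E,10R)-8-{[tert-butyl(dimethyl)silyloxy]methyl}-6-hydroxy-4-methylidene-10-(3-methylbutanoyloxy)cyclodeca-2,7-dien-1-yl]prop-2-enoate F2. Dess–Martin oxidation of the mixture gives the single enone tert-butyl 2-[(1R,2Z,7E,10R)-8-{[tert-butyl(dimethyl)silyloxy]methyl}-4-methylidene-10-(3-methylbutanoyloxy)-6-oxocyclodeca-2,7-dien-1-yl]prop-2-enoate F3. Reduction with (R)-2-methyl-CBS-oxazaborolidine and catecholborane at −40 °C (alkenyl as the large group) sets C2 as S under reagent control and the route is rejoined at 20.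

Step 7. The γ-alkynyl reagent may give low enantioselectivity or the anti adduct under chromium catalysis. The fallback sets out from 10 and 4. Indium powder in THF/H2O (Barbier allylation, syn-selective for Z-2-(bromomethyl)alkenoates) gives racemic tert-butyl (3S*,4R*,6E)-6-{[tert-butyl(dimethyl)silyloxy]methyl}-4-hydroxy-8,8-dimethoxy-2-methylidene-3-[(trimethylsilyl)ethynyl]oct-6-enoate F4. K2CO3 in MeOH removes the alkynyl silyl group to give racemic 12, that is 12 together with its enantiomer tert-butyl (3S,4S,6E)-6-{[tert-butyl(dimethyl)silyloxy]methyl}-3-ethynyl-4-hydroxy-8,8-dimethoxy-2-methylideneoct-6-enoate F5. Kinetic resolution with Candida antarctica lipase B and vinyl 3-methylbutanoate in MTBE acylates the 4R enantiomer, which installs the isovalerate at the same time, and the route is rejoined at 13 (at most 50% yield; F5 is left behind).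

**Further compounds**

F1 | step 14 | (3aR,4R,6E,8S,11S,11aS)-8-[tert-butyl(dimethyl)silyloxy]-6-{[tert-butyl(dimethyl)silyloxy]methyl}-11-iodo-3,10-dimethylidene-2-oxo-2,3,3a,4,5,8,9,10,11,11a-decahydrocyclodeca[b]furan-4-yl 3-methylbutanoate | C=C1C(=O)O[C@@H]2[C@@H](I)C(=C)C[C@H](O[Si](C)(C)C(C)(C)C)/C=C(/CO[Si](C)(C)C(C)(C)C)C[C@@H](OC(=O)CC(C)C)[C@@H]12
F2 | step 12 | tert-butyl 2-[(1R,2Z,6R,7E,10R)-8-{[tert-butyl(dimethyl)silyloxy]methyl}-6-hydroxy-4-methylidene-10-(3-methylbutanoyloxy)cyclodeca-2,7-dien-1-yl]prop-2-enoate | C=C(C(=O)OC(C)(C)C)[C@H]1/C=C\C(=C)C[C@@H](O)/C=C(/CO[Si](C)(C)C(C)(C)C)C[C@H]1OC(=O)CC(C)C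
F3 | step 12 | tert-butyl 2-[(1R,2Z,7E,10R)-8-{[tert-butyl(dimethyl)silyloxy]methyl}-4-methylidene-10-(3-methylbutanoyloxy)-6-oxocyclodeca-2,7-dien-1-yl]prop-2-enoate | C=C(C(=O)OC(C)(C)C)[C@H]1/C=C\C(=C)CC(=O)/C=C(/CO[Si](C)(C)C(C)(C)C)C[C@H]1OC(=O)CC(C)C
F4 | step 7 | tert-butyl (3S*,4R*,6E)-6-{[tert-butyl(dimethyl)silyloxy]methyl}-4-hydroxy-8,8-dimethoxy-2-methylidene-3-[(trimethylsilyl)ethynyl]oct-6-enoate (racemate; the 3S,4R enantiomer is drawn) | C=C(C(=O)OC(C)(C)C)[C@@H](C#C[Si](C)(C)C)[C@H](O)C/C(CO[Si](C)(C)C(C)(C)C)=C\C(OC)OC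
F5 | step 7 | tert-butyl (3S,4S,6E)-6-{[tert-butyl(dimethyl)silyloxy]methyl}-3-ethynyl-4-hydroxy-8,8-dimethoxy-2-methylideneoct-6-enoate | C=C(C(=O)OC(C)(C)C)[C@H](C#C)[C@@H](O)C/C(CO[Si](C)(C)C(C)(C)C)=C\C(OC)OC
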